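In ring B (C1–C6) the quaternary C1 with its two methyl groups lies next to the C2 carbinol, the imprint of a trisubstituted terpene epoxide opened at its tertiary carbon, and the cis C3–OH is the carbinol of the adjoining erythro epoxy alcohol; ring A carries the same C1'/C2' imprint without a C3' oxygen.
The C40 polyene is cut at C11=C12 and C11'=C12' into two C15 dienyl phosphonium salts (ring A, ring B) and 2,7-dimethylocta-2,4,6-trienedial; two Wittig reactions are followed by removal of three silyl ethers.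
Each C15 salt comes from a silyloxy β-cyclocitral (C5 phosphonate olefination, reduction, PPh3·HBr), and each cyclocitral from a hydroxy-cyclogeranyl acetate by silylation, deacetylation, oxidation and base conjugation of the alkene into C5=C6.
Ring B is formed first (step 8): MeAlCl2-induced epoxide–olefin cyclization of (5S,6S)-5-silyloxy-6,7-epoxygeranyl acetate makes the C1–C6 bond; the precursor comes from prenol by Sharpless epoxidation, oxidation and a Felkin-selective vinylogous Mukaiyama aldol with the senecioate dienolate.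
Ring A is formed second (step 17) by the same cyclization of (6R)-6,7-epoxygeranyl acetate, made by Shi epoxidation of geranyl acetate.

Key step: step 8

Remark: carotenoid numbering is used (ring carbons C1–C6, chain from C7, primes for the ring A half); TBS = tert-butyldimethylsilyl; the C4=C5 alkenes 11 and 23 are expected together with their exocyclic C5-methylene isomers, which are carried along and converge in steps 12 and 21.

Step 1
Reactants: 1 3-methylbut-2-en-1-ol (prenol)
Product: 2 [(2S)-3,3-dimethyloxiran-2-yl]methanol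
Conditions: Ti(OiPr)4 (5 mol%), L-(+)-diisopropyl tartrate (7 mol%), tBuOOH, 4 Å MS, CH2Cl2, −20 °C; non-aqueous work-up
Reagents that add atoms: tert-butyl hydroperoxide, CC(C)(C)OO
Why: Sharpless asymmetric epoxidation of a primary allylic alcohol, in which the L-(+)-tartrate titanium catalyst should deliver oxygen in the same facial sense as for geraniol and so give the (2S)-epoxy alcohol that becomes C2 of ring B.

Step 2
Reactants: 2 [(2S)-3,3-dimethyloxiran-2-yl]methanol
Product: 3 (2R)-3,3-dimethyloxirane-2-carbaldehyde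
Conditions: Dess–Martin periodinane, pyridine, CH2Cl2, 0 °C → rt; filtered through silica and used at once
Reagents that add atoms: none
Why: Dess–Martin oxidation under pyridine buffer converts the epoxy alcohol into the aldehyde without acid or strong base, so the epoxide and its stereocentre (R only through the changed CIP priorities) stay untouched.

Step 3
Reactants: 4 methyl 3-methylbut-2-enoate
Product: 6 tert-butyl[(1-methoxy-3-methylbuta-1,3-dien-1-yl)oxy]dimethylsilane, via lithium dienolate 5 (not isolated)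
Conditions: LiN(iPr)2, THF, −78 °C; then TBSCl, DMPU, −78 °C → rt
Reagents that add atoms: tert-butyldimethylsilyl chloride, CC(C)(C)[Si](C)(C)Cl
Why: Kinetic γ-deprotonation of the senecioate and O-silylation of the dienolate (silyl ketene acetal formation) is the standard access to this vinylogous Mukaiyama donor.

Step 4
Reactants: 3 (2R)-3,3-dimethyloxirane-2-carbaldehyde; 6 tert-butyl[(1-methoxy-3-methylbuta-1,3-dien-1-yl)oxy]dimethylsilane
Product: 7 methyl (2E,5S)-5-[(2S)-3,3-dimethyloxiran-2-yl]-5-hydroxy-3-methylpent-2-enoate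
Conditions: BF3·OEt2 (1.1 equiv), CH2Cl2, −78 °C; aq. NaHCO3
Reagents that add atoms: none
Why: Vinylogous Mukaiyama aldol reaction in which the γ-carbon of the silyl dienolate attacks the BF3-bound aldehyde through an open transition state anti to the epoxide C–O bond (Felkin–Anh, non-chelating Lewis acid), which should set the (5S) carbinol erythro to the epoxide, while the extended dienolate should give the (2E)-enoate.

Step 5
Reactants: 7 methyl (2E,5S)-5-[(2S)-3,3-dimethyloxiran-2-yl]-5-hydroxy-3-methylpent-2-enoate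
Product: 8 methyl (2E,5S)-5-(TBSO)-5-[(2S)-3,3-dimethyloxiran-2-yl]-3-methylpent-2-enoate
Conditions: TBSCl, imidazole, DMF, rt
Reagents that add atoms: tert-butyldimethylsilyl chloride, CC(C)(C)[Si](C)(C)Cl
Why: Imidazole-promoted silylation of the secondary alcohol is mild enough for the epoxide and masks the future C3 oxygen as an ether that cannot act as a neighbouring group.

Step 6
Reactants: 8 methyl (2E,5S)-5-(TBSO)-5-[(2S)-3,3-dimethyloxiran-2-yl]-3-methylpent-2-enoate
Product: 9 (2E,5S)-5-(TBSO)-5-[(2S)-3,3-dimethyloxiran-2-yl]-3-methylpent-2-en-1-ol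
Conditions: iBu2AlH (2.2 equiv), CH2Cl2, −78 °C; aq. KNaC4H4O6
Reagents that add atoms: none
Why: 1,2-Reduction of the α,β-unsaturated ester by iBu2AlH at low temperature gives the allylic alcohol and should leave the hindered trisubstituted epoxide and the silyl ether intact.

Step 7
Reactants: 9 (2E,5S)-5-(TBSO)-5-[(2S)-3,3-dimethyloxiran-2-yl]-3-methylpent-2-en-1-ol
Product: 10 (2E,5S)-5-(TBSO)-5-[(2S)-3,3-dimethyloxiran-2-yl]-3-methylpent-2-en-1-yl acetate [(5S,6S)-5-silyloxy-6,7-epoxygeranyl acetate]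
Conditions: Ac2O, pyridine, 4-(dimethylamino)pyridine (cat.), CH2Cl2, 0 °C
Reagents that add atoms: acetic anhydride, CC(=O)OC(C)=O
Why: Nucleophile-catalysed acetylation of the primary allylic alcohol installs the ester that is the usual terminus for Lewis-acid epoxy-olefin cyclizations of geranyl derivatives.

Step 8
Reactants: 10 (5S,6S)-5-silyloxy-6,7-epoxygeranyl acetate
Product: 11 [(1R,4S,5R)-4-(TBSO)-5-hydroxy-2,6,6-trimethylcyclohex-2-en-1-yl]methyl acetate
Conditions: MeAlCl2 (2.2 equiv), CH2Cl2, −78 °C; aq. KNaC4H4O6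
Reagents that add atoms: none
Why: MeAlCl2 coordinates to the oxirane oxygen and loosens its bond to the tertiary carbon (future C1); the trisubstituted alkene then bonds through C6 to C1 on the face opposite the departing oxygen, and the resulting tertiary C5 cation is quenched by proton loss from C4 or from the C5 methyl group. The closest known reaction is the Lewis-acid epoxide-initiated cation–olefin monocyclization of 6,7-epoxygeranyl acetate to hydroxy-cyclogeranyl acetates. Ring B closes in a 6-endo mode with respect to both partners (6-endo-trig at the alkene, endo opening of the epoxide at its distal carbon) through a chair with the C2 oxygen and the acetoxymethyl arm equatorial. The one new stereocentre, C6, is set by the E alkene geometry in that chair and is removed again in step 12, whereas the C2–O bond is never broken, C3 takes no part and the inversion falls on the non-stereogenic C1, so the erythro pair of 10 should emerge as the cis 2,3-dioxygen pair. The step needs ring closure to beat the 1,2-hydride shift to a C2 ketone and needs cleavage at the tertiary C–O bond only; the tertiary cation, the low temperature and the electron-withdrawing silyloxy group next to C2 (which disfavours positive charge there) should secure this, and a silyl ether has no carbonyl oxygen with which to intercept the cation as an acyl group would.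

Step 9
Reactants: 11 [(1R,4S,5R)-4-(TBSO)-5-hydroxy-2,6,6-trimethylcyclohex-2-en-1-yl]methyl acetate
Product: 12 [(1R,4S,5R)-4,5-bis(TBSO)-2,6,6-trimethylcyclohex-2-en-1-yl]methyl acetate
Conditions: TBSOTf, 2,6-lutidine, CH2Cl2, −78 → 0 °C
Reagents that add atoms: tert-butyldimethylsilyl triflate, CC(C)(C)[Si](C)(C)OS(=O)(=O)C(F)(F)F
Why: Silylation with the reactive silyl triflate is needed for the hindered neopentyl-type C2 hydroxyl and blocks lactol formation with the cis C6 formyl group made in step 11.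

Step 10
Reactants: 12 [(1R,4S,5R)-4,5-bis(TBSO)-2,6,6-trimethylcyclohex-2-en-1-yl]methyl acetate
Product: 13 [(1R,4S,5R)-4,5-bis(TBSO)-2,6,6-trimethylcyclohex-2-en-1-yl]methanol
Conditions: K2CO3 (0.2 equiv), MeOH, rt
Reagents that add atoms: none
Why: Base-catalysed transesterification with methanol removes the primary acetate while the silyl ethers are stable.

Step 11
Reactants: 13 [(1R,4S,5R)-4,5-bis(TBSO)-2,6,6-trimethylcyclohex-2-en-1-yl]methanol
Product: 14 (1R,4S,5R)-4,5-bis(TBSO)-2,6,6-trimethylcyclohex-2-ene-1-carbaldehyde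
Conditions: Dess–Martin periodinane, pyridine, CH2Cl2, 0 °C → rt
Reagents that add atoms: none
Why: Dess–Martin oxidation of the hindered primary alcohol gives the β,γ-unsaturated aldehyde under buffered conditions that do not yet move the alkene.

Step 12
Reactants: 14 (1R,4S,5R)-4,5-bis(TBSO)-2,6,6-trimethylcyclohex-2-ene-1-carbaldehyde
Product: 15 (4S,5R)-4,5-bis(TBSO)-2,6,6-trimethylcyclohex-1-ene-1-carbaldehyde
Conditions: 1,8-diazabicyclo[5.4.0]undec-7-ene (DBU, 0.3 equiv), CH2Cl2, rt
Reagents that add atoms: none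
Why: Base-mediated conjugation of a β,γ-unsaturated aldehyde, in which DBU removes the C6 proton and reprotonation of the dienolate at C4 (or at the exocyclic carbon) should give the tetrasubstituted C5=C6 enal from every alkene isomer and C6 epimer, erasing the C6 stereocentre.

Step 13
Reactants: 15 (4S,5R)-4,5-bis(TBSO)-2,6,6-trimethylcyclohex-1-ene-1-carbaldehyde; 16 triethyl 3-methyl-4-phosphonobut-2-enoate
Product: 18 ethyl (2E,4E)-5-[(4S,5R)-4,5-bis(TBSO)-2,6,6-trimethylcyclohex-1-en-1-yl]-3-methylpenta-2,4-dienoate, via lithiated phosphonate 17 (not isolated)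
Conditions: 16 and LiN(SiMe3)2, THF, −78 → 0 °C; then 15, 0 °C → rt
Reagents that add atoms: none
Why: Horner–Wadsworth–Emmons olefination at the phosphorus-bearing carbon of the C5 phosphonate gives the (E)-C7=C8 bond of the dienoate, the standard C10 + C5 extension of β-cyclocitrals, and a minor 2Z isomer can be removed by chromatography; the lithium anion at low temperature is chosen here to keep the medium as mild as possible for the enal that carries the C3 silyloxy group.

Step 14
Reactants: 18 ethyl (2E,4E)-5-[(4S,5R)-4,5-bis(TBSO)-2,6,6-trimethylcyclohex-1-en-1-yl]-3-methylpenta-2,4-dienoate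
Product: 19 (2E,4E)-5-[(4S,5R)-4,5-bis(TBSO)-2,6,6-trimethylcyclohex-1-en-1-yl]-3-methylpenta-2,4-dien-1-ol
Conditions: iBu2AlH (2.2 equiv), CH2Cl2, −78 °C; aq. KNaC4H4O6
Reagents that add atoms: none
Why: Reduction of the dienoate by iBu2AlH gives the primary dienyl alcohol without touching the silyl ethers.

Step 15
Reactants: 19 (2E,4E)-5-[(4S,5R)-4,5-bis(TBSO)-2,6,6-trimethylcyclohex-1-en-1-yl]-3-methylpenta-2,4-dien-1-ol
Product: 20 [(2E,4E)-5-[(4S,5R)-4,5-bis(TBSO)-2,6,6-trimethylcyclohex-1-en-1-yl]-3-methylpenta-2,4-dien-1-yl]triphenylphosphonium bromide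
Conditions: PPh3·HBr, CH2Cl2, rt
Reagents that add atoms: triphenylphosphine hydrobromide, Br.c1ccc(cc1)P(c1ccccc1)c1ccccc1
Why: Phosphonium salt formation by SN1-type substitution, in which the acid ionises the dienylic alcohol and triphenylphosphine captures the terminal carbon of the pentadienyl cation, under aprotic conditions that the secondary silyl ethers should survive.

Step 16
Reactants: 21 geranyl acetate
Product: 22 (2E)-5-[(2R)-3,3-dimethyloxiran-2-yl]-3-methylpent-2-en-1-yl acetate [(6R)-6,7-epoxygeranyl acetate]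
Conditions: D-fructose-derived Shi ketone (1,2:4,5-di-O-isopropylidene-β-D-erythro-2,3-hexodiulo-2,6-pyranose, 0.3 equiv), KHSO5 (as Oxone), K2CO3, Bu4NHSO4, MeCN/CH2(OMe)2/aq. Na2B4O7 buffer, 0 °C
Reagents that add atoms: potassium peroxymonosulfate, [K+].[O-]S(=O)(=O)OO
Why: Shi asymmetric epoxidation, in which the chiral dioxirane attacks the electron-rich distal 6,7-alkene (the 2,3-alkene is deactivated by the allylic acetate) and is expected to give the (6R)-epoxide, as this ketone gives (R,R)-epoxides from trans and trisubstituted alkenes.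

Step 17
Reactants: 22 (6R)-6,7-epoxygeranyl acetate
Product: 23 [(1S,5R)-5-hydroxy-2,6,6-trimethylcyclohex-2-en-1-yl]methyl acetate
Conditions: MeAlCl2 (2.2 equiv), CH2Cl2, −78 °C; aq. KNaC4H4O6
Reagents that add atoms: none
Why: Known Lewis-acid epoxide-initiated cation–olefin cyclization of 6,7-epoxygeranyl acetate, in which anti opening at the tertiary carbon through a chair closes ring A (6-endo), keeps the C–O stereocentre as the (2'R) carbinol and gives the C4'=C5' and exocyclic alkene isomers, both usable.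

Step 18
Reactants: 23 [(1S,5R)-5-hydroxy-2,6,6-trimethylcyclohex-2-en-1-yl]methyl acetate
Product: 24 [(1S,5R)-5-(TBSO)-2,6,6-trimethylcyclohex-2-en-1-yl]methyl acetate
Conditions: TBSOTf, 2,6-lutidine, CH2Cl2, −78 → 0 °C
Reagents that add atoms: tert-butyldimethylsilyl triflate, CC(C)(C)[Si](C)(C)OS(=O)(=O)C(F)(F)F
Why: Silylation with the silyl triflate protects the hindered neopentyl-type C2' hydroxyl for the oxidation and olefination steps.

Step 19
Reactants: 24 [(1S,5R)-5-(TBSO)-2,6,6-trimethylcyclohex-2-en-1-yl]methyl acetate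
Product: 25 [(1S,5R)-5-(TBSO)-2,6,6-trimethylcyclohex-2-en-1-yl]methanol
Conditions: K2CO3 (0.2 equiv), MeOH, rt
Reagents that add atoms: none
Why: Base-catalysed transesterification with methanol cleaves the acetate and leaves the silyl ether.

Step 20
Reactants: 25 [(1S,5R)-5-(TBSO)-2,6,6-trimethylcyclohex-2-en-1-yl]methanol
Product: 26 (1S,5R)-5-(TBSO)-2,6,6-trimethylcyclohex-2-ene-1-carbaldehyde
Conditions: Dess–Martin periodinane, pyridine, CH2Cl2, 0 °C → rt
Reagents that add atoms: none
Why: Dess–Martin oxidation gives the β,γ-unsaturated aldehyde without moving the alkene.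

Step 21
Reactants: 26 (1S,5R)-5-(TBSO)-2,6,6-trimethylcyclohex-2-ene-1-carbaldehyde
Product: 27 (5R)-5-(TBSO)-2,6,6-trimethylcyclohex-1-ene-1-carbaldehyde
Conditions: 1,8-diazabicyclo[5.4.0]undec-7-ene (DBU, 0.3 equiv), CH2Cl2, rt
Reagents that add atoms: none
Why: Base-mediated conjugation (deprotonation at C6', reprotonation at C4' or at the exocyclic carbon) should convert both alkene isomers into the tetrasubstituted C5'=C6' enal, the C2' silyloxy group being remote from the dienolate.

Step 22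
Reactants: 27 (5R)-5-(TBSO)-2,6,6-trimethylcyclohex-1-ene-1-carbaldehyde; 16 triethyl 3-methyl-4-phosphonobut-2-enoate
Product: 29 ethyl (2E,4E)-5-[(5R)-5-(TBSO)-2,6,6-trimethylcyclohex-1-en-1-yl]-3-methylpenta-2,4-dienoate, via sodium phosphonate anion 28 (not isolated)
Conditions: 16 and NaN(SiMe3)2, THF, −78 → 0 °C; then 27, 0 °C → rt
Reagents that add atoms: none
Why: Horner–Wadsworth–Emmons olefination of the sodium anion of the C5 phosphonate at its phosphorus-bearing carbon gives the (E)-C7'=C8' dienoate; the more reactive sodium anion, the classical form of this reagent, is used because enal 27 is hindered and carries no leaving group near the carbonyl that a stronger base could expel.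

Step 23
Reactants: 29 ethyl (2E,4E)-5-[(5R)-5-(TBSO)-2,6,6-trimethylcyclohex-1-en-1-yl]-3-methylpenta-2,4-dienoate
Product: 30 (2E,4E)-5-[(5R)-5-(TBSO)-2,6,6-trimethylcyclohex-1-en-1-yl]-3-methylpenta-2,4-dien-1-ol
Conditions: iBu2AlH (2.2 equiv), CH2Cl2, −78 °C; aq. KNaC4H4O6
Reagents that add atoms: none
Why: Reduction of the dienoate by iBu2AlH gives the dienyl alcohol.

Step 24
Reactants: 30 (2E,4E)-5-[(5R)-5-(TBSO)-2,6,6-trimethylcyclohex-1-en-1-yl]-3-methylpenta-2,4-dien-1-ol
Product: 31 [(2E,4E)-5-[(5R)-5-(TBSO)-2,6,6-trimethylcyclohex-1-en-1-yl]-3-methylpenta-2,4-dien-1-yl]triphenylphosphonium bromide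
Conditions: PPh3·HBr, CH2Cl2, rt
Reagents that add atoms: triphenylphosphine hydrobromide, Br.c1ccc(cc1)P(c1ccccc1)c1ccccc1
Why: Phosphonium salt formation through the pentadienyl cation as in step 15.

Step 25
Reactants: 31 ring A C15 phosphonium bromide; 32 (2E,4E,6E)-2,7-dimethylocta-2,4,6-trienedial
Product: 34 (2E,4E,6E,8E,10E,12E)-13-[(5R)-5-(TBSO)-2,6,6-trimethylcyclohex-1-en-1-yl]-2,7,11-trimethyltrideca-2,4,6,8,10,12-hexaenal, via ring A ylide 33 (not isolated)
Conditions: 32 (3 equiv), NaOMe, CH2Cl2/MeOH, 0 °C → rt; then heptane, 80 °C, dark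
Reagents that add atoms: none
Why: Wittig olefination of the semi-stabilised allylic ylide with an excess of the symmetrical C10 dialdehyde should favour mono-condensation, and heating equilibrates a Z isomer at the new C11'=C12' bond to the all-E polyenal.

Step 26
Reactants: 20 ring B C15 phosphonium bromide; 34 ring A C25 hexaenal
Product: 36 (2R,3S,2'R)-2,3,2'-tris(TBSO)-β,β-carotene (all-E), via ring B ylide 35 (not isolated)
Conditions: NaOMe, CH2Cl2/MeOH, rt; then heptane, 80 °C, dark, argon
Reagents that add atoms: none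
Why: The second Wittig olefination (C15 + C25) forms the C11=C12 bond under NaOMe, which the silyl ethers tolerate, and thermal stereomutation converts the hindered Z isomer at the new bond into the all-E carotenoid.

Step 27
Reactants: 36 (2R,3S,2'R)-2,3,2'-tris(TBSO)-β,β-carotene
Product: 37 (2R,3S,2'R)-β,β-carotene-2,3,2'-triol (CNP0391393.1)
Conditions: Bu4NF (6 equiv), THF, rt → 40 °C, dark, argon
Reagents that add atoms: none
Why: Fluoride-mediated desilylation cleaves the three silyl ethers under non-acidic conditions that spare the polyene and do not touch the three carbinol centres.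

Compound list
1 | 3-methylbut-2-en-1-ol (prenol) | CC(C)=CCO | starting material
2 | [(2S)-3,3-dimethyloxiran-2-yl]methanol | OC[C@@H]1OC1(C)C | intermediate
3 | (2R)-3,3-dimethyloxirane-2-carbaldehyde | O=C[C@@H]1OC1(C)C | intermediate
4 | methyl 3-methylbut-2-enoate | COC(=O)C=C(C)C | starting material
5 | lithium 1-methoxy-3-methylbuta-1,3-dien-1-olate | [Li+].COC([O-])=CC(C)=C | intermediate
6 | tert-butyl[(1-methoxy-3-methylbuta-1,3-dien-1-yl)oxy]dimethylsilane (ketene acetal geometry not defined) | COC(O[Si](C)(C)C(C)(C)C)=CC(C)=C | intermediate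
7 | methyl (2E,5S)-5-[(2S)-3,3-dimethyloxiran-2-yl]-5-hydroxy-3-methylpent-2-enoate | COC(=O)/C=C(C)/C[C@H](O)[C@@H]1OC1(C)C | intermediate
8 | methyl (2E,5S)-5-(TBSO)-5-[(2S)-3,3-dimethyloxiran-2-yl]-3-methylpent-2-enoate | COC(=O)/C=C(C)/C[C@H](O[Si](C)(C)C(C)(C)C)[C@@H]1OC1(C)C | intermediate
9 | (2E,5S)-5-(TBSO)-5-[(2S)-3,3-dimethyloxiran-2-yl]-3-methylpent-2-en-1-ol | OC/C=C(C)/C[C@H](O[Si](C)(C)C(C)(C)C)[C@@H]1OC1(C)C | intermediate
10 | (2E,5S)-5-(TBSO)-5-[(2S)-3,3-dimethyloxiran-2-yl]-3-methylpent-2-en-1-yl acetate | CC(=O)OC/C=C(C)/C[C@H](O[Si](C)(C)C(C)(C)C)[C@@H]1OC1(C)C | intermediate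
11 | [(1R,4S,5R)-4-(TBSO)-5-hydroxy-2,6,6-trimethylcyclohex-2-en-1-yl]methyl acetate | CC(=O)OC[C@@H]1C(C)=C[C@H](O[Si](C)(C)C(C)(C)C)[C@H](O)C1(C)C | intermediate
12 | [(1R,4S,5R)-4,5-bis(TBSO)-2,6,6-trimethylcyclohex-2-en-1-yl]methyl acetate | CC(=O)OC[C@@H]1C(C)=C[C@H](O[Si](C)(C)C(C)(C)C)[C@H](O[Si](C)(C)C(C)(C)C)C1(C)C | intermediate
13 | [(1R,4S,5R)-4,5-bis(TBSO)-2,6,6-trimethylcyclohex-2-en-1-yl]methanol | OC[C@@H]1C(C)=C[C@H](O[Si](C)(C)C(C)(C)C)[C@H](O[Si](C)(C)C(C)(C)C)C1(C)C | intermediate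
14 | (1R,4S,5R)-4,5-bis(TBSO)-2,6,6-trimethylcyclohex-2-ene-1-carbaldehyde | O=C[C@@H]1C(C)=C[C@H](O[Si](C)(C)C(C)(C)C)[C@H](O[Si](C)(C)C(C)(C)C)C1(C)C | intermediate
15 | (4S,5R)-4,5-bis(TBSO)-2,6,6-trimethylcyclohex-1-ene-1-carbaldehyde | O=CC1=C(C)C[C@H](O[Si](C)(C)C(C)(C)C)[C@H](O[Si](C)(C)C(C)(C)C)C1(C)C | intermediate
16 | triethyl 3-methyl-4-phosphonobut-2-enoate (E/Z mixture as purchased) | CCOC(=O)C=C(C)CP(=O)(OCC)OCC | starting material
17 | lithium salt of 16 deprotonated at C4 | [Li+].CCOC(=O)C=C(C)[CH-]P(=O)(OCC)OCC | intermediate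
18 | ethyl (2E,4E)-5-[(4S,5R)-4,5-bis(TBSO)-2,6,6-trimethylcyclohex-1-en-1-yl]-3-methylpenta-2,4-dienoate | CCOC(=O)/C=C(C)/C=C/C1=C(C)C[C@H](O[Si](C)(C)C(C)(C)C)[C@H](O[Si](C)(C)C(C)(C)C)C1(C)C | intermediate
19 | (2E,4E)-5-[(4S,5R)-4,5-bis(TBSO)-2,6,6-trimethylcyclohex-1-en-1-yl]-3-methylpenta-2,4-dien-1-ol | OC/C=C(C)/C=C/C1=C(C)C[C@H](O[Si](C)(C)C(C)(C)C)[C@H](O[Si](C)(C)C(C)(C)C)C1(C)C | intermediate
20 | [(2E,4E)-5-[(4S,5R)-4,5-bis(TBSO)-2,6,6-trimethylcyclohex-1-en-1-yl]-3-methylpenta-2,4-dien-1-yl]triphenylphosphonium bromide | [Br-].c1ccccc1[P+](c1ccccc1)(c1ccccc1)C/C=C(C)/C=C/C1=C(C)C[C@H](O[Si](C)(C)C(C)(C)C)[C@H](O[Si](C)(C)C(C)(C)C)C1(C)C | intermediate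
21 | geranyl acetate [(2E)-3,7-dimethylocta-2,6-dien-1-yl acetate] | CC(C)=CCC/C(C)=C/COC(C)=O | starting material
22 | (2E)-5-[(2R)-3,3-dimethyloxiran-2-yl]-3-methylpent-2-en-1-yl acetate | CC(=O)OC/C=C(C)/CC[C@H]1OC1(C)C | intermediate
23 | [(1S,5R)-5-hydroxy-2,6,6-trimethylcyclohex-2-en-1-yl]methyl acetate | CC(=O)OC[C@H]1C(C)=CC[C@@H](O)C1(C)C | intermediate
24 | [(1S,5R)-5-(TBSO)-2,6,6-trimethylcyclohex-2-en-1-yl]methyl acetate | CC(=O)OC[C@H]1C(C)=CC[C@@H](O[Si](C)(C)C(C)(C)C)C1(C)C | intermediate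
25 | [(1S,5R)-5-(TBSO)-2,6,6-trimethylcyclohex-2-en-1-yl]methanol | OC[C@H]1C(C)=CC[C@@H](O[Si](C)(C)C(C)(C)C)C1(C)C | intermediate
26 | (1S,5R)-5-(TBSO)-2,6,6-trimethylcyclohex-2-ene-1-carbaldehyde | O=C[C@H]1C(C)=CC[C@@H](O[Si](C)(C)C(C)(C)C)C1(C)C | intermediate
27 | (5R)-5-(TBSO)-2,6,6-trimethylcyclohex-1-ene-1-carbaldehyde | O=CC1=C(C)CC[C@@H](O[Si](C)(C)C(C)(C)C)C1(C)C | intermediate
28 | sodium salt of 16 deprotonated at C4 | [Na+].CCOC(=O)C=C(C)[CH-]P(=O)(OCC)OCC | intermediate
29 | ethyl (2E,4E)-5-[(5R)-5-(TBSO)-2,6,6-trimethylcyclohex-1-en-1-yl]-3-methylpenta-2,4-dienoate | CCOC(=O)/C=C(C)/C=C/C1=C(C)CC[C@@H](O[Si](C)(C)C(C)(C)C)C1(C)C | intermediate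
30 | (2E,4E)-5-[(5R)-5-(TBSO)-2,6,6-trimethylcyclohex-1-en-1-yl]-3-methylpenta-2,4-dien-1-ol | OC/C=C(C)/C=C/C1=C(C)CC[C@@H](O[Si](C)(C)C(C)(C)C)C1(C)C | intermediate
31 | [(2E,4E)-5-[(5R)-5-(TBSO)-2,6,6-trimethylcyclohex-1-en-1-yl]-3-methylpenta-2,4-dien-1-yl]triphenylphosphonium bromide | [Br-].c1ccccc1[P+](c1ccccc1)(c1ccccc1)C/C=C(C)/C=C/C1=C(C)CC[C@@H](O[Si](C)(C)C(C)(C)C)C1(C)C | intermediate
32 | (2E,4E,6E)-2,7-dimethylocta-2,4,6-trienedial | O=C/C(C)=C/C=C/C=C(C)/C=O | starting material
33 | ylide of 31 (phosphonium 1-ide at the carbon next to phosphorus) | c1ccccc1[P+](c1ccccc1)(c1ccccc1)[CH-]/C=C(C)/C=C/C1=C(C)CC[C@@H](O[Si](C)(C)C(C)(C)C)C1(C)C | intermediate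
34 | (2E,4E,6E,8E,10E,12E)-13-[(5R)-5-(TBSO)-2,6,6-trimethylcyclohex-1-en-1-yl]-2,7,11-trimethyltrideca-2,4,6,8,10,12-hexaenal | O=C/C(C)=C/C=C/C=C(C)/C=C/C=C(C)/C=C/C1=C(C)CC[C@@H](O[Si](C)(C)C(C)(C)C)C1(C)C | intermediate
35 | ylide of 20 (phosphonium 1-ide at the carbon next to phosphorus) | c1ccccc1[P+](c1ccccc1)(c1ccccc1)[CH-]/C=C(C)/C=C/C1=C(C)C[C@H](O[Si](C)(C)C(C)(C)C)[C@H](O[Si](C)(C)C(C)(C)C)C1(C)C | intermediate
36 | (2R,3S,2'R)-2,3,2'-tris(TBSO)-β,β-carotene, all-E | CC1=C(/C=C/C(C)=C/C=C/C(C)=C/C=C/C=C(C)/C=C/C=C(C)/C=C/C2=C(C)C[C@H](O[Si](C)(C)C(C)(C)C)[C@H](O[Si](C)(C)C(C)(C)C)C2(C)C)C(C)(C)[C@H](O[Si](C)(C)C(C)(C)C)CC1 | intermediate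
37 | (2R,3S,2'R)-β,β-carotene-2,3,2'-triol, all-E | CC1=C(/C=C/C(C)=C/C=C/C(C)=C/C=C/C=C(C)/C=C/C=C(C)/C=C/C2=C(C)C[C@H](O)[C@H](O)C2(C)C)C(C)(C)[C@H](O)CC1 | target

Total step count: 27. Longest linear sequence: 16 steps (steps 1, 2, 4–15, 26 and 27).

Steps most likely to fail

1. Step 8. The activated epoxide may rearrange by 1,2-hydride shift to the C2 ketone, or be opened by chloride, faster than the alkene closes the ring. The productive chair has to carry the C3 silyloxy group axial and 1,3 to an axial C1 methyl, and partial loss of the silyl group under the Lewis acid would add to this. Fallback: from 10, the same C1–C6 bond is closed by a radical instead of a cation. Trivalent titanium (Cp2TiCl, generated from Cp2TiCl2 and Mn dust in THF, rt) opens the epoxide homolytically to the tertiary C1 radical, which adds 6-endo to C6. β-Hydride loss from the resulting tertiary alkyltitanium should give the exocyclic-methylene hydroxy acetate F1. TBSOTf/2,6-lutidine then gives the bis-silyl ether F2, K2CO3/MeOH the primary alcohol F3, and Dess–Martin oxidation the exocyclic-methylene aldehyde F4. DBU conjugates F4 to 15, where the main route resumes.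

2. Step 4. The Lewis acid may open or rearrange the trisubstituted epoxide of 3 before the carbon–carbon bond forms, and facial selectivity at the aldehyde may be poor. Fallback: from 6, the C5 carbinol and the epoxide are set in separate, independently controlled operations. A SiCl4-mediated vinylogous aldol addition of 6 to commercial 3-methylbut-2-enal, catalysed by a chiral bisphosphoramide of the enantiomeric series that gives the 5R alcohol, should give the dienol ester F5. Hydroxyl-directed epoxidation with mCPBA (NaHCO3, CH2Cl2, 0 °C) under allylic 1,3-strain control gives the threo epoxy alcohol F6. Mitsunobu inversion at C5 (4-nitrobenzoic acid, PPh3, diisopropyl azodicarboxylate) gives the erythro 4-nitrobenzoate F7, and K2CO3/MeOH releases 7.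

3. Step 12. The dienolate that moves the double bond may expel the C3 silyloxy group (vinylogous β-elimination to a cyclohexadienal) instead of being reprotonated at C4. Fallback: from 12, the alkene is put in place by hydration and aldol-type dehydration, so that no carbanion is generated next to C3. Mukaiyama hydration of the C4=C5 and exocyclic alkene isomers (Co(acac)2 cat., PhSiH3, O2, iPrOH) gives the C5 tertiary alcohol F8. K2CO3/MeOH gives the diol F9 and Dess–Martin oxidation the β-hydroxy aldehyde F10. Mesylation–elimination (MsCl, Et3N, CH2Cl2, 0 °C) through the simple C6 enolate then delivers 15 regiospecifically.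

Further compounds
F1 | step 8 | exocyclic isomer of 11: [(1R,4S,5R)-4-(TBSO)-5-hydroxy-6,6-dimethyl-2-methylidenecyclohexyl]methyl acetate | CC(=O)OC[C@@H]1C(=C)C[C@H](O[Si](C)(C)C(C)(C)C)[C@H](O)C1(C)C
F2 | step 8 | exocyclic isomer of 12 (bis-TBS ether of F1) | CC(=O)OC[C@@H]1C(=C)C[C@H](O[Si](C)(C)C(C)(C)C)[C@H](O[Si](C)(C)C(C)(C)C)C1(C)C
F3 | step 8 | exocyclic isomer of 13 (primary alcohol from F2) | OC[C@@H]1C(=C)C[C@H](O[Si](C)(C)C(C)(C)C)[C@H](O[Si](C)(C)C(C)(C)C)C1(C)C
F4 | step 8 | exocyclic isomer of 14 (aldehyde from F3) | O=C[C@@H]1C(=C)C[C@H](O[Si](C)(C)C(C)(C)C)[C@H](O[Si](C)(C)C(C)(C)C)C1(C)C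
F5 | step 4 | methyl (2E,5R)-5-hydroxy-3,7-dimethylocta-2,6-dienoate | COC(=O)/C=C(C)/C[C@@H](O)C=C(C)C
F6 | step 4 | methyl (2E,5R)-5-[(2S)-3,3-dimethyloxiran-2-yl]-5-hydroxy-3-methylpent-2-enoate (threo) | COC(=O)/C=C(C)/C[C@@H](O)[C@@H]1OC1(C)C
F7 | step 4 | methyl (2E,5S)-5-[(2S)-3,3-dimethyloxiran-2-yl]-3-methyl-5-[(4-nitrobenzoyl)oxy]pent-2-enoate | COC(=O)/C=C(C)/C[C@H](OC(=O)c1ccc(cc1)[N+](=O)[O-])[C@@H]1OC1(C)C
F8 | step 12 | C5 tertiary alcohol from 12: [4,5-bis(TBSO)-2-hydroxy-2,6,6-trimethylcyclohexyl]methyl acetate (C5 epimers, carotenoid numbering) | CC(=O)OC[C@@H]1C(C)(O)C[C@H](O[Si](C)(C)C(C)(C)C)[C@H](O[Si](C)(C)C(C)(C)C)C1(C)C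
F9 | step 12 | diol from F8: 4,5-bis(TBSO)-2-(hydroxymethyl)-1,3,3-trimethylcyclohexan-1-ol | OC[C@@H]1C(C)(O)C[C@H](O[Si](C)(C)C(C)(C)C)[C@H](O[Si](C)(C)C(C)(C)C)C1(C)C
F10 | step 12 | β-hydroxy aldehyde from F9: 4,5-bis(TBSO)-2-hydroxy-2,6,6-trimethylcyclohexane-1-carbaldehyde | O=C[C@@H]1C(C)(O)C[C@H](O[Si](C)(C)C(C)(C)C)[C@H](O[Si](C)(C)C(C)(C)C)C1(C)C
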